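- The red run has your flask's coupling partner charge, 22.0 mM, but twice its capture agent.

| flask | starting material | coupling partner | capture agent | remark | time |
|---|---|---|---|---|---|
| blue | 20 mM | 31 mM | 0.40 mM | run made earlier |  |
| green | 20 mM | 48 mM | 0.40 mM | run made earlier |  |
| red | 20 mM | 22 mM | 0.80 mM | run made earlier |  |
| flask | 20 mM | 22.0 mM | 0.400 mM |  | 15 d |

- blue (time / d: side product / %, target / %): 1.25: 5.9, 5.2; 3.00: 11.2, 17.1; 8.00: 13.5, 29.0; 20.0: 13.8, 32.3
- green (time / d: side product / %, target / %): 2.50: 8.2, 13.7; 6.00: 8.8, 22.9; 12.0: 8.5, 26.3; 20.0: 8.7, 26.9
- red (time / d: side product / %, target / %): 1.25: 4.1, 5.7; 3.00: 8.7, 15.1; 8.00: 15.0, 28.7; 20.0: 15.7, 33.1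

(standard deviation of a reading: 0.5 percentage points)

- share of side product in side product plus target at 10 h
- share of side product in side product plus target at 2.5 d
- share of side product in side product plus target at 15 d
- which of side product and target there is more of at 15 d

- in percentages every species weighs as the starting material in it: one side product counts as two
- a reading or a percentage of target counts all its forms, free or not

- Divide side product by target at the last reading and time drops out. Call this ρ, a selectivity, and call s the share of side product in side product plus target.
- Coupling partner must be known well. Blue and green differ in partner charge and not in capture agent: ρ reads 0.427 in blue and 0.323 in green. Taken as a power of partner charge, ρ falls with exponent n, the partner order of the selectivity, 0.637. With starting material and capture agent as in these two runs, a factor of 2 in partner divides ρ by 1.56.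
- Time matters little late on: red's s moves 2.2 percentage points between 8.00 d and 20.0 d, and 15 d lies between them.
- Capture agent is the open doubt. Carried from blue to 22.0 mM by n, ρ becomes 0.532, so s is 34.7% at the flask's capture agent. Red, with that partner charge and twice the capture agent, reads ρ 0.474, so s 32.2%.
- Starting material is 20 mM in blue, green, red and the flask, so these runs do not test it and the step to the flask needs no correction for it.
- My reckoning: s between 32.2% and 34.7% at 15 d, and target leads, since both values of ρ are below one.
- The forecast says 60% at 10 h, 39% at 2.5 d and 33% at 15 d, with target ahead, reasoning that the “side-product share starts high and falls with time”.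
- The flask gives 33.5%, 39.7% and 32.4% at those times, with target ahead. Its share at 1.50 d is 41.0%, higher than at 10 h, so in the flask the share climbs before it falls. Its ρ at 15 d is 0.478, below the 0.532 that n gave.

    starting material + coupling partner → intermediate A (k = 2.60 M⁻¹ h⁻¹)
    coupling partner + intermediate A ⇌ intermediate B (K = 37.0 M⁻¹, k = 1.10 M⁻¹ h⁻¹)
    intermediate A ⇌ target (K = 0.790, k = 0.00640 h⁻¹)
    starting material + intermediate B → side product (k = 1.80 M⁻¹ h⁻¹)
    crystals ⇌ target, rate k5*(cs5 - [target]) while solid is left; crystals form when [target] > cs5 (solubility = 11.0 mM, k = 3.20 h⁻¹)
    capture agent + intermediate A → trapped intermediate (k = 0.620 M⁻¹ h⁻¹)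

- In the flask, starting material and coupling partner first formed intermediate A: at 1.50 d, 31.3% starting material remained and intermediate A stood at 48.2%. By 15.0 d, starting material, the limiting reagent, was down to 1.91%, while intermediate A, the resting state, held 44.0%, more than target's 33.4%.
- In a neighbour flask with 55 mM of partner, n carries the flask's ρ to 0.267, so s is 21.1%. That neighbour computes to 23.6% at 15 d.

The numbers in the tables are simulated from invented constants.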